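The numbers in the tables were generated by integration with made-up constants; the scatter is artificial.

The catalyst is conserved through its round: each target made is one finished turn, after which the same catalyst stands free again. So, for a single round of stages in series, the time per turn is the sum of the stage times, and the apparent order in partner is the share of that sum spent on the stage whose rate follows partner. I therefore began with the turn time, the inverse of the turnover frequency: catalyst charged over the rate of making target.

the same everywhere: starting material 0.050 M; partner 0.125 M
- larch: free catalyst 5 mM; run made earlier
- ash: free catalyst 11 mM; run made earlier
- flask: free catalyst 7.5 mM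

| larch: time / h | larch: target / % | ash: time / h | ash: target / % |
|---|---|---|---|
| 0.500 | 0.5 | 0.500 | 2.0 |
| 0.833 | 3.4 | 1.50 | 13.2 |
| 1.50 | 5.3 | 3.00 | 25.1 |
| 3.00 | 11.1 | 4.00 | 30.9 |
| 6.00 | 20.0 | 6.00 | 40.4 |

(each reading ± 0.5 percentage points)

- apparent order in partner when 30% of the starting material are converted (percent change of the rate of making target for one percent more partner charged)

- the analysis behind the earlier runs scatters by 0.5 percentage points, standard deviation
- no earlier run changes the charge of partner; that part of a forecast is a guess

Between 1.50 h and 6.00 h, the larch run gave 3.06 h and the ash run gave 3.64 h. The flask's catalyst charge lies between theirs, so I took the mean, 3.35 h, as its turn time.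

My first objection was that the turn time did not hold still. In the ash run it was 2.77 h up to 3.00 h and 4.31 h afterwards, longer than before. If catalyst was leaving the round, a time counted per catalyst charged overstated the turn of the working catalyst, so I kept it as a figure to correct.

My second objection was worse: neither run changed partner, and a quick or a slow partner stage could sit inside the same sum. My reckoning therefore stopped at an order between zero and one.

The forecast gave 0.8, within 0.2 to 1.2, noting that “Nothing here measures the partner order directly”.

The flask gave an order of 0.0017 at 3.12 h, and twice the partner multiplied the rate by 1.00.

    starting material + free catalyst ⇌ catalyst intermediate A (K = 17.0 M⁻¹, k = 120 M⁻¹ h⁻¹)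
    catalyst intermediate A → catalyst intermediate B (k = 5.46 h⁻¹)
    partner + catalyst intermediate B → catalyst intermediate C (k = 3170 M⁻¹ h⁻¹)
    catalyst intermediate C → free catalyst + target (k = 0.935 h⁻¹)
    catalyst intermediate C → spent catalyst (k = 0.299 h⁻¹)

At 3.00 h, catalyst intermediate B, the form that meets partner, held 0.107% of the flask's catalyst, and catalyst intermediate C held 36.1%. My turn time of 3.35 h stood against the flask's own 3.03 h at 3.12 h, catalyst charged over rate; taking off the 37.0% of spent catalyst at 3.00 h gives the working catalyst a turn time of 1.91 h. With partner at 88.7%, its stage lasted 0.00285 h, a share of 0.00149.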